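**Retrosynthetic overview**

1. The hydroperoxy-enone is revealed last by a singlet-oxygen ene reaction of the 7(11)-en-8-one (cuauhtemone 3-angelate). The angelate is attached to the cis-3α,4α-diol, which comes from OsO4 on eudesma-3,7(11)-dien-8-one.
2. Key disconnection: ring B of that dienone is traced back to a five-membered ring. A one-carbon ring expansion shifts the quaternary carbon C10 from the carbonyl carbon C8 to an inserted CH2 (C9) of a 2-isopropylidene trans-hydrindan-1-one.
3. The isopropylidene comes from acetone at the only α-CH2 of the hydrindanone. The C3=C4 alkene and 5α-H come from the annulation enone by 1,2-reduction and reductive 1,3-transposition.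
4. The enone is the amino-acid-mediated Robinson annulation product of 2-methylcyclopentane-1,3-dione and ethyl vinyl ketone; this step sets C10.
5. Ring order: five-membered ring (purchased) → ring A (annulation) → ring B (expansion of the five-membered ring).

Assumption: decalins use eudesmane numbering (C10 quaternary, C8 carbonyl, α = face opposite the C10 methyl); a telescoped one-flask sequence counts as one step; lithium salts, catalyst-bound species and transient betaines are not numbered.

**Route**

Step 1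
Reactants: 1 2-methylcyclopentane-1,3-dione; 2 pent-1-en-3-one (ethyl vinyl ketone)
Product: 4 (7aS)-4,7a-dimethyl-2,3,7,7a-tetrahydro-1H-indene-1,5(6H)-dione, via triketone 3 (not isolated)
Conditions: Et3N (1 mol %), MeCN, 23 °C; then L-phenylalanine (1 equiv), (1S)-(+)-10-camphorsulfonic acid (0.5 equiv), 70 °C; recrystallise
Reagents that add atoms: none
Why: Michael addition followed by an L-phenylalanine-mediated Hajos–Parrish-type intramolecular aldol condensation (Robinson annulation), in which the enamine/acid transition state selects one of the two enantiotopic ring carbonyls and sets the quaternary centre (future C10) as S (about 90% ee expected before recrystallisation).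

Step 2
Reactants: 4 (7aS)-4,7a-dimethyl-2,3,7,7a-tetrahydro-1H-indene-1,5(6H)-dione
Product: 5 (5S,7aS)-5-hydroxy-4,7a-dimethyl-2,3,5,6,7,7a-hexahydro-1H-inden-1-one
Conditions: NaBH4 (1.0 equiv), CeCl3·7H2O (1.1 equiv), MeOH, −78 °C
Reagents that add atoms: none
Why: Luche reduction, in which the cerium-modified hard hydride reduces the conjugated carbonyl 1,2 in preference to the neopentyl cyclopentanone at low temperature, and axial attack anti to the angular methyl gives the alcohol cis to that methyl (5S).

Step 3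
Reactants: 5 (5S,7aS)-5-hydroxy-4,7a-dimethyl-2,3,5,6,7,7a-hexahydro-1H-inden-1-one
Product: 8 (3aS,7aS)-4,7a-dimethyl-2,3,3a,6,7,7a-hexahydro-1H-inden-1-one, via sulfonylhydrazine adduct 6 (not isolated), via allylic diazene 7 (not isolated)
Conditions: 2-nitrobenzenesulfonylhydrazide (NBSH), PPh3, DEAD, N-methylmorpholine, −30 °C; then 23 °C
Reagents that add atoms: none
Why: Myers reductive 1,3-transposition: Mitsunobu substitution by NBSH inverts C5, loss of sulfinic acid gives the monoalkyl diazene, and its retro-ene loss of N2 delivers hydrogen to C3a on the face opposite the angular methyl, setting the trans ring fusion (future 5α-H) and placing the alkene at the future C3=C4.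

Step 4
Reactants: 8 (3aS,7aS)-4,7a-dimethyl-2,3,3a,6,7,7a-hexahydro-1H-inden-1-one; 9 acetone
Product: 12 (3aS,7aS)-4,7a-dimethyl-2-(propan-2-ylidene)-2,3,3a,6,7,7a-hexahydro-1H-inden-1-one, via aldol adduct 10 (not isolated), via aldol mesylate 11 (not isolated)
Conditions: LiN(i-Pr)2, THF, −78 °C; 9; MsCl, −78 → 0 °C; DBU, 23 °C
Reagents that add atoms: none
Why: Directed aldol condensation: the enolate can form only at the single α-methylene (the other α-carbon is quaternary), the tertiary aldolate is mesylated and eliminated (E1cB), and DBU equilibrates any isopropenyl isomer to the conjugated isopropylidene ketone; no stereocentre is created.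

Step 5
Reactants: 12 (3aS,7aS)-4,7a-dimethyl-2-(propan-2-ylidene)-2,3,3a,6,7,7a-hexahydro-1H-inden-1-one
Product: 14 (5R,10R)-eudesma-3,7(11)-dien-8-one [(4aR,8aR)-5,8a-dimethyl-3-(propan-2-ylidene)-3,4,4a,7,8,8a-hexahydronaphthalen-2(1H)-one], via silyl ketone 13 (not isolated)
Conditions: TMSCHN2, BF3·OEt2, CH2Cl2, −78 → −20 °C; then K2CO3 (cat.), MeOH, 23 °C
Reagents that add atoms: (trimethylsilyl)diazomethane, C[Si](C)(C)C=[N+]=[N-]
Why: Proposed new method: a Lewis-acid-promoted diazoalkane homologation (Büchner–Curtius–Schlotterbeck/Tiffeneau–Demjanov type; closest known case is the BF3-promoted TMSCHN2 ring enlargement of saturated cycloalkanones, where the less substituted carbon normally migrates) applied to an α-alkylidene, α′-quaternary cyclopentanone, in which TMSCHN2 adds to the BF3-activated carbonyl and the diazonium betaine can collapse only by 1,2-shift of the sp3 quaternary carbon (C10, with retention) because, by analogy with acid-promoted diazo insertions into conjugated ketones that occur on the saturated side, the alkenyl carbon does not migrate and its retention stabilises the developing oxocarbenium, so CH2 (C9) is inserted between C10 and C8 to form six-membered ring B with the enone intact, and methanolysis removes the C9 silyl group.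

Step 6
Reactants: 14 (5R,10R)-eudesma-3,7(11)-dien-8-one
Product: 15 cuauhtemone, (3R,4S,5R,10R)-3α,4α-dihydroxyeudesm-7(11)-en-8-one
Conditions: OsO4 (2 mol %), N-methylmorpholine N-oxide, acetone/H2O, 23 °C
Reagents that add atoms: osmium tetroxide, O=[Os](=O)(=O)=O; N-methylmorpholine N-oxide, C[N+]1([O-])CCOCC1; water, O
Why: Upjohn syn-dihydroxylation, in which OsO4 reacts only with the electron-rich trisubstituted C3=C4 alkene (the tetrasubstituted enone alkene is inert) from the α face opposite the axial C10 methyl, setting 3α-OH (3R) and 4α-OH/4β-CH3 (4S) together.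

Step 7
Reactants: 15 cuauhtemone; 16 angelic acid, (Z)-2-methylbut-2-enoic acid
Product: 18 (3R,4S,5R,10R)-3α-angeloyloxy-4α-hydroxyeudesm-7(11)-en-8-one, via mixed anhydride 17 (not isolated)
Conditions: 16, 2,4,6-trichlorobenzoyl chloride, Et3N, toluene, 23 °C; then 15, 75 °C
Reagents that add atoms: none
Why: Yamaguchi-type esterification through the mixed anhydride, which acylates the secondary 3α-hydroxyl while the tertiary 4α-hydroxyl is inert, and omitting a nucleophilic amine catalyst keeps the Z (angelate) geometry from isomerising to tiglate.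

Step 8
Reactants: 18 (3R,4S,5R,10R)-3α-angeloyloxy-4α-hydroxyeudesm-7(11)-en-8-one
Product: 19 (3R,4S,5R,10R)-3α-angeloyloxy-4α-hydroxy-11-hydroperoxyeudesm-6-en-8-one (target)
Conditions: O2, tetraphenylporphyrin (1 mol %), white LED, CH2Cl2, 0 °C
Reagents that add atoms: dioxygen, O=O
Why: Schenck ene reaction of singlet oxygen, where for an α,β-unsaturated ketone hydrogen is abstracted from the alkyl group geminal to the carbonyl (C6–H), so the hydroperoxide forms at C11 and the alkene moves to C6=C7 in conjugation with C8=O; no stereocentre is created and the electron-poorer angelate alkene reacts more slowly.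

**Compound list**

1 | 2-methylcyclopentane-1,3-dione | CC1C(=O)CCC1=O | starting material
2 | pent-1-en-3-one (ethyl vinyl ketone) | CCC(=O)C=C | starting material
3 | 2-methyl-2-(3-oxopentyl)cyclopentane-1,3-dione (not isolated) | CCC(=O)CCC1(C)C(=O)CCC1=O | intermediate
4 | (7aS)-4,7a-dimethyl-2,3,7,7a-tetrahydro-1H-indene-1,5(6H)-dione | C[C@]12CCC(=O)C(C)=C1CCC2=O | intermediate
5 | (5S,7aS)-5-hydroxy-4,7a-dimethyl-2,3,5,6,7,7a-hexahydro-1H-inden-1-one (OH cis to the angular methyl) | C[C@]12CC[C@H](O)C(C)=C1CCC2=O | intermediate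
6 | 1-[(5R,7aS)-4,7a-dimethyl-1-oxo-2,3,5,6,7,7a-hexahydro-1H-inden-5-yl]-1-(2-nitrobenzenesulfonyl)hydrazine (N trans to the angular methyl; not isolated) | C[C@]12CC[C@@H](N(N)S(=O)(=O)c3ccccc3[N+](=O)[O-])C(C)=C1CCC2=O | intermediate
7 | (5R,7aS)-5-diazenyl-4,7a-dimethyl-2,3,5,6,7,7a-hexahydro-1H-inden-1-one (not isolated) | C[C@]12CC[C@@H](N=N)C(C)=C1CCC2=O | intermediate
8 | (3aS,7aS)-4,7a-dimethyl-2,3,3a,6,7,7a-hexahydro-1H-inden-1-one (trans ring fusion, C4=C5 alkene) | C[C@]12CCC=C(C)[C@@H]1CCC2=O | intermediate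
9 | acetone | CC(C)=O | starting material
10 | (3aS,7aS)-2-(2-hydroxypropan-2-yl)-4,7a-dimethyl-2,3,3a,6,7,7a-hexahydro-1H-inden-1-one (C2 epimers, formed as the lithium alkoxide; not isolated) | C[C@]12CCC=C(C)[C@@H]1CC(C(C)(C)O)C2=O | intermediate
11 | 2-[(3aS,7aS)-4,7a-dimethyl-1-oxo-2,3,3a,6,7,7a-hexahydro-1H-inden-2-yl]propan-2-yl methanesulfonate (C2 epimers; not isolated) | C[C@]12CCC=C(C)[C@@H]1CC(C(C)(C)OS(C)(=O)=O)C2=O | intermediate
12 | (3aS,7aS)-4,7a-dimethyl-2-(propan-2-ylidene)-2,3,3a,6,7,7a-hexahydro-1H-inden-1-one | C[C@]12CCC=C(C)[C@@H]1CC(=C(C)C)C2=O | intermediate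
13 | 9-(trimethylsilyl)eudesma-3,7(11)-dien-8-one (5α-H, 10β-CH3; C9 epimers; not isolated) | C[C@]12CCC=C(C)[C@@H]1CC(=C(C)C)C(=O)C2[Si](C)(C)C | intermediate
14 | (5R,10R)-eudesma-3,7(11)-dien-8-one | C[C@]12CCC=C(C)[C@@H]1CC(=C(C)C)C(=O)C2 | intermediate
15 | cuauhtemone, (3R,4S,5R,10R)-3α,4α-dihydroxyeudesm-7(11)-en-8-one | O[C@@H]1CC[C@]2(C)CC(=O)C(=C(C)C)C[C@H]2[C@]1(C)O | intermediate
16 | angelic acid, (Z)-2-methylbut-2-enoic acid | C/C=C(/C)C(=O)O | starting material
17 | (Z)-2-methylbut-2-enoic 2,4,6-trichlorobenzoic anhydride (not isolated) | C/C=C(/C)C(=O)OC(=O)c1c(Cl)cc(Cl)cc1Cl | intermediate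
18 | (3R,4S,5R,10R)-3α-angeloyloxy-4α-hydroxyeudesm-7(11)-en-8-one | C/C=C(/C)C(=O)O[C@@H]1CC[C@]2(C)CC(=O)C(=C(C)C)C[C@H]2[C@]1(C)O | intermediate
19 | (3R,4S,5R,10R)-3α-angeloyloxy-4α-hydroxy-11-hydroperoxyeudesm-6-en-8-one | C/C=C(/C)C(=O)O[C@@H]1CC[C@]2(C)CC(=O)C(C(C)(C)OO)=C[C@H]2[C@]1(C)O | target

**Totals**

Total step count: 8. Longest linear sequence: 8 steps (1 → 19).

**Three steps most likely to fail, with fallbacks**

Step 2 (chemoselectivity: the saturated cyclopentanone may also be reduced). The fallback sets out from 4 and returns at 8. Both carbonyls are reduced on purpose with excess NaBH4/CeCl3·7H2O in MeOH at 0 °C to the diol (1S,5S,7aS)-4,7a-dimethyl-2,3,5,6,7,7a-hexahydro-1H-indene-1,5-diol F1. The NBSH/PPh3/DEAD transposition is then applied; only the allylic hydroxyl undergoes Mitsunobu substitution, because the neopentyl C1 hydroxyl is inert. It passes through the sulfonylhydrazine adduct 1-[(1S,5R,7aS)-1-hydroxy-4,7a-dimethyl-2,3,5,6,7,7a-hexahydro-1H-inden-5-yl]-1-(2-nitrobenzenesulfonyl)hydrazine F2 and the allylic diazene (1S,5R,7aS)-5-diazenyl-4,7a-dimethyl-2,3,5,6,7,7a-hexahydro-1H-inden-1-ol F3 to the alkenol (1S,3aS,7aS)-4,7a-dimethyl-2,3,3a,6,7,7a-hexahydro-1H-inden-1-ol F4. Oxidation with Dess–Martin periodinane (CH2Cl2, 23 °C) gives 8. The selectivity problem is replaced by a redox detour of one extra step.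

Step 3 (Mitsunobu substitution at a hindered allylic carbon next to a fully substituted alkene carbon; SN2′ attack or elimination may compete). The fallback sets out from 5 and returns at 8. Formylation of 5 (formic acetic anhydride, pyridine, 0 °C) gives the allylic formate (5S,7aS)-4,7a-dimethyl-1-oxo-2,3,5,6,7,7a-hexahydro-1H-inden-5-yl formate F5. Tsuji–Mandai hydrogenolysis follows (Pd(OAc)2, PBu3, THF, 23–50 °C; zerovalent palladium forms in situ). Ionisation with inversion places palladium on the face opposite the angular methyl, decarboxylation of the formate gives a palladium hydride, and reductive elimination delivers hydride to the more substituted allyl terminus (C3a) from that same face. This gives the trans-fused alkene 8 without a Mitsunobu step.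

Step 5 (the proposed new ring expansion; the hindered conjugated carbonyl may not add the diazoalkane, or epoxide formation or alkenyl migration may intervene). The fallback uses known chemistry, sets out from 8 and returns at 14, with ring expansion and isopropylidene introduction in the opposite order. Dibromomethyllithium (CH2Br2, lithium 2,2,6,6-tetramethylpiperidide, THF, −78 °C) adds to 8 to give the carbinol (1S,3aS,7aS)-1-(dibromomethyl)-4,7a-dimethyl-2,3,3a,6,7,7a-hexahydro-1H-inden-1-ol F6. n-BuLi (2.2 equiv, −78 → 0 °C) generates the β-oxido carbenoid, which rearranges with preferential migration of the more substituted (quaternary) carbon; protonation gives the ring-expanded ketone (4aR,8aR)-5,8a-dimethyl-3,4,4a,7,8,8a-hexahydronaphthalen-2(1H)-one F7. The LiN(i-Pr)2/acetone/MsCl/DBU sequence of step 4 is then applied, the enolate forming at the C7 methylene away from the quaternary centre. It passes through the aldol (4aR,8aR)-3-(2-hydroxypropan-2-yl)-5,8a-dimethyl-3,4,4a,7,8,8a-hexahydronaphthalen-2(1H)-one F8 and its mesylate 2-[(4aR,8aR)-5,8a-dimethyl-2-oxo-1,2,3,4,4a,7,8,8a-octahydronaphthalen-3-yl]propan-2-yl methanesulfonate F9 to 14.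

**Further compounds**

F1 | step 2 | (1S,5S,7aS)-4,7a-dimethyl-2,3,5,6,7,7a-hexahydro-1H-indene-1,5-diol | C[C@]12CC[C@H](O)C(C)=C1CC[C@@H]2O
F2 | step 2 | 1-[(1S,5R,7aS)-1-hydroxy-4,7a-dimethyl-2,3,5,6,7,7a-hexahydro-1H-inden-5-yl]-1-(2-nitrobenzenesulfonyl)hydrazine | C[C@]12CC[C@@H](N(N)S(=O)(=O)c3ccccc3[N+](=O)[O-])C(C)=C1CC[C@@H]2O
F3 | step 2 | (1S,5R,7aS)-5-diazenyl-4,7a-dimethyl-2,3,5,6,7,7a-hexahydro-1H-inden-1-ol | C[C@]12CC[C@@H](N=N)C(C)=C1CC[C@@H]2O
F4 | step 2 | (1S,3aS,7aS)-4,7a-dimethyl-2,3,3a,6,7,7a-hexahydro-1H-inden-1-ol | C[C@]12CCC=C(C)[C@@H]1CC[C@@H]2O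
F5 | step 3 | (5S,7aS)-4,7a-dimethyl-1-oxo-2,3,5,6,7,7a-hexahydro-1H-inden-5-yl formate | C[C@]12CC[C@H](OC=O)C(C)=C1CCC2=O
F6 | step 5 | (1S,3aS,7aS)-1-(dibromomethyl)-4,7a-dimethyl-2,3,3a,6,7,7a-hexahydro-1H-inden-1-ol | C[C@]12CCC=C(C)[C@@H]1CC[C@@]2(O)C(Br)Br
F7 | step 5 | (4aR,8aR)-5,8a-dimethyl-3,4,4a,7,8,8a-hexahydronaphthalen-2(1H)-one | C[C@]12CCC=C(C)[C@@H]1CCC(=O)C2
F8 | step 5 | (4aR,8aR)-3-(2-hydroxypropan-2-yl)-5,8a-dimethyl-3,4,4a,7,8,8a-hexahydronaphthalen-2(1H)-one (C3 epimers) | C[C@]12CCC=C(C)[C@@H]1CC(C(C)(C)O)C(=O)C2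
F9 | step 5 | 2-[(4aR,8aR)-5,8a-dimethyl-2-oxo-1,2,3,4,4a,7,8,8a-octahydronaphthalen-3-yl]propan-2-yl methanesulfonate (C3 epimers) | C[C@]12CCC=C(C)[C@@H]1CC(C(C)(C)OS(C)(=O)=O)C(=O)C2
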